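Everything rests on reading ring C as a masked 8-oxabicyclo[3.2.1]octenone. C9 (the epoxide CH) and C13 (the B/C ring-fusion CH) are the ends of the five-carbon segment C9–C13, and C7 (quaternary, methyl-bearing) with C8 (its ring-C CH2) is a 1,1-disubstituted alkene. A 3-oxidopyrylium ylide built on C9–C13, tethered through ring A to that alkene, closes rings B and C in one intramolecular (5+2) cycloaddition that forms C7–C13 and C8–C9 and sets C7, C9 and C13. The precursor is a trans-1,2-disubstituted cyclopentane (ring A) carrying an acetoxypyranone and a 3-methylbut-3-enyl chain; the bridging oxygen later serves to install H-13 and the C9=C10 alkene.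

Key step: step 8

Remark on numbering (local, used throughout): ring A = C1 (tertiary carbinol), C2 (lactone CH–O), C3, C4 (quaternary, bears C18H2O), C14 (ring-fusion CH); ring B = C4, C5, C6, C7 (quaternary, bears C19H3), C13 (ring-fusion CH), C14; ring C = C7, C8, C9, C10 (bears C20H3), C11, C12, C13; lactone = C1, C15 (bears C16H2=), C17(=O), O, C2. β is the face carrying C18; the target has 18-CH2OAc β, H-14 α, 1-OH α, lactone O and C15 β, 19-CH3 α, H-13 β, epoxide O β.

Remark on mixtures: the carbinol centre C13 (compounds 7–12) and the anomeric centre C9 (11, 12) are carried as mixtures and drawn without configuration, because both become sp2 in ylide 13.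

Assumption: keto ester 4 and the chiral imidazolinium carbene precursor of step 2 are taken as purchasable; the ligand enantiomer is the one that gives the C4 configuration drawn.

Step 1
Reactants: 1 4-bromo-2-methylbut-1-ene
Product: 3 (3-methylbut-3-en-1-yl)[(trimethylsilyl)methyl]zinc, via alkylzinc bromide 2 (not isolated)
Conditions: Zn dust (activated with BrCH2CH2Br and TMSCl), LiCl, THF, 50 °C; then Me3SiCH2Li (1.0 equiv, pentane), −78 °C to rt; solvent exchange to toluene, lithium salts removed by centrifugation; used as titrated solution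
Reagents that add atoms: zinc, [Zn]; (trimethylsilyl)methyllithium, [Li]C[Si](C)(C)C
Why: LiCl-promoted direct insertion of zinc into the primary C–Br bond, then exchange of bromide on zinc for the trimethylsilylmethyl group, should give a mixed diorganozinc whose silylmethyl group is a non-transferable ligand, so that each zinc carries exactly one transferable butenyl group for the ligand-controlled conjugate addition; the remote 1,1-disubstituted alkene is inert.

Step 2
Reactants: 4 methyl 3-oxocyclopent-1-ene-1-carboxylate; 3 (3-methylbut-3-en-1-yl)[(trimethylsilyl)methyl]zinc; 5 4-methylfuran-2-carbaldehyde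
Product: 7 cis-fused keto-lactone, via zinc enolate 6 (not isolated)
Conditions: (CuOTf)2·C6H6 (2.5 mol %), chiral sulfonate-bearing imidazolinium salt (carbene precursor, 5 mol %), 3 (3 equiv), toluene/t-BuOMe, −30 °C; then 5, −78 to 0 °C; aq NH4Cl; PPTS (cat.), CH2Cl2, rt
Reagents that add atoms: none
Why: Copper-catalysed asymmetric conjugate addition of a diorganozinc to a cyclic γ-keto ester should set the quaternary C4 under ligand control, with only the butenyl group of 3 passing to copper because the trimethylsilylmethyl group stays on zinc, the zinc enolate then adds to 5 at C14 (aldol) preferentially syn to the smaller ester group, and because only that cis aldolate can lactonise, retro-aldol equilibration funnels material into 7 and fixes H-14.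

Step 3
Reactants: 7 cis-fused keto-lactone
Product: 8 ketal lactone
Conditions: 1,2-bis(trimethylsilyloxy)ethane, TMSOTf (5 mol %), CH2Cl2, −78 to −20 °C; pyridine quench
Reagents that add atoms: 1,2-bis(trimethylsilyloxy)ethane, C[Si](C)(C)OCCO[Si](C)(C)C
Why: Aprotic silyl-transfer ketalisation should mask the C1 ketone without the base that would cause β-elimination of the C13 acyloxy group, and once C1 is no longer a carbonyl C14 cannot epimerise.

Step 4
Reactants: 8 ketal lactone
Product: 9 ring-A diol
Conditions: LiAlH4, THF, 0 °C; H2O, 15 % NaOH, H2O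
Reagents that add atoms: none
Why: Hydride reduction of the lactone should release C18H2OH and the C13 furyl carbinol, which are necessarily cis on ring A (and trans to the butenyl chain) because both come from one cis-fused lactone.

Step 5
Reactants: 9 ring-A diol
Product: 10 primary TBS ether
Conditions: TBSCl (1.05 equiv), imidazole, CH2Cl2, 0 °C
Reagents that add atoms: tert-butyldimethylsilyl chloride, CC(C)(C)[Si](C)(C)Cl
Why: The primary alcohol should silylate much faster than the hindered secondary furyl carbinol, which protects C18–O for the later Mitsunobu and enolate steps.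

Step 6
Reactants: 10 primary TBS ether
Product: 11 pyranone lactol
Conditions: VO(acac)2 (5 mol %), t-BuOOH (1.3 equiv), CH2Cl2, 0 °C to rt
Reagents that add atoms: tert-butyl hydroperoxide, CC(C)(C)OO
Why: Hydroxyl-directed furan oxidation with ring expansion (Achmatowicz rearrangement) should give the 6-hydroxy-2H-pyran-3(6H)-one with the furan methyl on C10, the remote alkene being untouched.

Step 7
Reactants: 11 pyranone lactol
Product: 12 pyranone acetate
Conditions: Ac2O, pyridine, DMAP (cat.), CH2Cl2, 0 °C
Reagents that add atoms: acetic anhydride, CC(=O)OC(C)=O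
Why: Acylation of the anomeric hydroxyl installs the leaving group for ylide generation.

Step 8
Reactants: 12 pyranone acetate
Product: 14 oxa-bridged tetracyclic enone, via oxidopyrylium ylide 13 (not isolated)
Conditions: DBU (1.5 equiv), MeCN (0.005 M), 60 °C
Reagents that add atoms: none
Why: Base-induced loss of acetic acid from 12 gives the 3-oxidopyrylium ylide 13, whose termini C13 (pyrylium C2) and C9 (pyrylium C6) add suprafacially across the tethered C7=C8 alkene in a thermally allowed (5+2) cycloaddition, the nucleophilic CH2 terminus C8 bonding to the oxocarbenium-like C9 and the enolate-like C13 to the more substituted C7. The closest known reaction type is the intramolecular oxidopyrylium–alkene cycloaddition of 6-acetoxypyranones that carry a four-atom tether to an unactivated alkene. Ring B (C4–C5–C6–C7–C13–C14) closes as the tether ring through the C7–C13 bond, and ring C (C7–C8–C9–C10–C11–C12–C13) closes as the seven-membered cycloadduct ring through C7–C13 plus C8–C9, spanned for now by the C9–O–C13 bridge. The oxabicyclo[3.2.1] framework forces the tether carbon C6 exo and the C19 methyl endo on C7, so C19 is anti to the bridging oxygen, and the trans arrangement of the two arms on ring A (fixed in steps 2 to 4, not epimerisable while C1 is a ketal) admits only the chair-like ring-B transition state with C1 and C3 equatorial, which puts the bridging oxygen β on C9 and C13 and C19 α on C7. The step needs the intramolecular cycloaddition to outrun ylide dimerisation, which high dilution and the gem-disubstituted tether should secure, and it needs the C7-to-C13 regiochemistry, which the tether length and the polarity match secure.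

Step 9
Reactants: 14 oxa-bridged tetracyclic enone
Product: 15 C1 ketone
Conditions: PPTS (0.3 equiv), acetone/H2O (10:1), 50 °C
Reagents that add atoms: water, O
Why: Mild acid-catalysed ketal hydrolysis should free the C1 ketone while the TBS ether and the bridging ether survive, and H-14 should stay α because the cis-A/B epimer would place C1 axial on ring B, syn to the axial C19 methyl.

Step 10
Reactants: 15 C1 ketone
Product: 17 2α-hydroxy ketone, via lithium enolate 16 (not isolated)
Conditions: LiHMDS (1.1 equiv), THF, −78 °C; 2-(phenylsulfonyl)-3-phenyloxaziridine (1.3 equiv), −78 °C; aq NH4Cl at −78 °C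
Reagents that add atoms: 2-(phenylsulfonyl)-3-phenyloxaziridine, O=S(=O)(c1ccccc1)N1OC1c1ccccc1
Why: Kinetic deprotonation should take the C2 methylene and not the ring-fusion C14–H (the C12 enone has no α′ hydrogen), and the N-sulfonyloxaziridine should transfer oxygen to the enolate face anti to the β C18 substituent, giving the 2α alcohol.

Step 11
Reactants: 17 2α-hydroxy ketone
Product: 18 2β-bromoacetate
Conditions: PPh3 (2 equiv), DIAD (2 equiv), BrCH2CO2H (2 equiv), toluene, 0 °C to rt (betaine preformed)
Reagents that add atoms: bromoacetic acid, OC(=O)CBr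
Why: Mitsunobu esterification should displace the oxyphosphonium at the carbonyl-activated C2 with inversion, which places the acyloxy group β and installs the Reformatsky donor in the same operation.

Step 12
Reactants: 18 2β-bromoacetate
Product: 20 hydroxy lactone γ-hydroxy enone, via samarium enolate 19 (not isolated)
Conditions: SmI2 (2.2 equiv), THF, −78 °C; then MeOH (10 equiv), SmI2 (2.5 equiv), −78 °C; air, aq Na2S2O3/NaHCO3
Reagents that add atoms: none
Why: C–Br reduction gives a samarium ester enolate that adds to the C1 ketone from the β face to which it is tied (intramolecular Reformatsky reaction), so the lactone is cis-fused and the new tertiary hydroxyl is α, and the further SmI2 cleaves the C13–O bond α to the C12 ketone, after which protonation should give the trans-B/C ketone with H-13 β (the epimer would set C12 axial, syn to C18) and free the 9β-hydroxyl.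

Step 13
Reactants: 20 hydroxy lactone γ-hydroxy enone
Product: 23 β,γ-unsaturated ketone, via sulfonylhydrazine adduct 21 (not isolated), via allylic diazene 22 (not isolated)
Conditions: PPh3, DEAD, 2-nitrobenzenesulfonohydrazide, THF, −30 to 23 °C
Reagents that add atoms: none
Why: Mitsunobu displacement of the secondary allylic 9-hydroxyl by the sulfonylhydrazide, loss of sulfinic acid and retro-ene extrusion of N2 from the allylic diazene should move the alkene to C9=C10 and deliver hydrogen to C11 (reductive 1,3-transposition), the tertiary 1-hydroxyl being inert.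

Step 14
Reactants: 23 β,γ-unsaturated ketone
Product: 25 C12-deoxy olefin lactone, via tosylhydrazone 24 (not isolated)
Conditions: TsNHNH2 (1.5 equiv), MeOH, 40 °C; concentrate; catecholborane (3 equiv), CHCl3, 0 °C; NaOAc·3H2O, 60 °C
Reagents that add atoms: none
Why: Catecholborane reduction of the tosylhydrazone of an unconjugated ketone and decomposition of the resulting diazene should turn C12=O into CH2 under near-neutral conditions that leave the C9=C10 alkene, the lactone, the silyl ether and C13 unchanged.

Step 15
Reactants: 25 C12-deoxy olefin lactone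
Product: 28 α-methylene lactone, via Mannich base 26 (not isolated), via ammonium iodide 27 (not isolated)
Conditions: LDA (2.5 equiv), THF, −78 °C; N,N-dimethylmethyleneiminium iodide (3 equiv), −78 to 0 °C; work-up; MeI (excess), MeOH, rt; aq NaHCO3, CH2Cl2, rt
Reagents that add atoms: N,N-dimethylmethyleneiminium iodide, C=[N+](C)C.[I-]
Why: The alkoxide–enolate dianion of the β-hydroxy lactone should be aminomethylated at C15 (Mannich reaction), and quaternisation followed by E1cB loss of trimethylamine gives the exocyclic methylene, the 1-alkoxide being too poor a leaving group to compete.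

Step 16
Reactants: 28 α-methylene lactone
Product: 29 primary alcohol
Conditions: HF·pyridine, pyridine/THF, 0 °C to rt
Reagents that add atoms: none
Why: Buffered fluoride should cleave the primary silyl ether without exposing the Michael-acceptor lactone to basic fluoride.

Step 17
Reactants: 29 primary alcohol
Product: 30 primary acetate
Conditions: Ac2O, pyridine, CH2Cl2, 0 °C to rt
Reagents that add atoms: acetic anhydride, CC(=O)OC(C)=O
Why: The primary hydroxyl should be acetylated selectively, the tertiary 1α-hydroxyl being unreactive without a nucleophilic catalyst.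

Step 18
Reactants: 30 primary acetate
Product: 31 target
Conditions: mCPBA (1.1 equiv), NaHCO3, CH2Cl2, 0 °C
Reagents that add atoms: 3-chloroperoxybenzoic acid, OOC(=O)c1cccc(Cl)c1
Why: Peracid epoxidation (Prilezhaev reaction) should take the electron-rich trisubstituted C9=C10 alkene in preference to the electron-poor methylene lactone, and from the β face because the axial α C19 methyl on the homoallylic C7 shields the α face.

Compound list

1 | 4-bromo-2-methylbut-1-ene | C=C(C)CCBr | starting material
2 | (3-methylbut-3-en-1-yl)zinc bromide | C=C(C)CC[Zn]Br | intermediate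
3 | (3-methylbut-3-en-1-yl)[(trimethylsilyl)methyl]zinc | C=C(C)CC[Zn]C[Si](C)(C)C | intermediate
4 | methyl 3-oxocyclopent-1-ene-1-carboxylate | COC(=O)C1=CC(=O)CC1 | starting material
5 | 4-methylfuran-2-carbaldehyde | Cc1coc(C=O)c1 | starting material
6 | [(trimethylsilyl)methyl]zinc (R)-3-(methoxycarbonyl)-3-(3-methylbut-3-en-1-yl)cyclopent-1-en-1-olate | C=C(C)CC[C@@]1(C(=O)OC)CCC(O[Zn]C[Si](C)(C)C)=C1 | intermediate
7 | (3aS,6aR)-6a-(3-methylbut-3-en-1-yl)-3-(4-methylfuran-2-yl)tetrahydro-1H-cyclopenta[c]furan-1,4(3H)-dione; cis-fused, lactone C=O is C18, position 3 is C13 (both epimers) | O=C1OC(c2cc(C)co2)[C@H]3C(=O)CC[C@@]13CCC(C)=C | intermediate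
8 | C1 ethylene ketal (spiro-1,3-dioxolane) of 7; cis-fused lactone, butenyl α on C4, H-14 α | O=C1OC(c2cc(C)co2)[C@H]3C4(OCCO4)CC[C@@]13CCC(C)=C | intermediate
9 | ring-A diol: C1 ethylene ketal; C4 bears C18H2OH (β) and the 3-methylbut-3-enyl chain (α); C14 bears H (α) and the CH(OH)(4-methylfuran-2-yl) arm (β) | OC[C@]1(CCC(C)=C)CCC2(OCCO2)[C@@H]1C(O)c1cc(C)co1 | intermediate
10 | 18-O-TBS ether of 9 | CC(C)(C)[Si](C)(C)OC[C@]1(CCC(C)=C)CCC2(OCCO2)[C@@H]1C(O)c1cc(C)co1 | intermediate
11 | 6-hydroxy-5-methyl-2H-pyran-3(6H)-one carrying at its C2 (= C13) the ring-A unit of 10 (C14, H α) | CC(C)(C)[Si](C)(C)OC[C@]1(CCC(C)=C)CCC2(OCCO2)[C@@H]1C1OC(O)C(C)=CC1=O | intermediate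
12 | 6-acetoxy derivative of 11 | CC(C)(C)[Si](C)(C)OC[C@]1(CCC(C)=C)CCC2(OCCO2)[C@@H]1C1OC(OC(C)=O)C(C)=CC1=O | intermediate
13 | 5-methyl-3-oxidopyrylium ylide, 2-substituted by the ring-A unit | CC(C)(C)[Si](C)(C)OC[C@]1(CCC(C)=C)CCC2(OCCO2)[C@@H]1c1[o+]cc(C)cc1[O-] | intermediate
14 | cycloadduct: rings A, B, C with a 9β,13β-oxygen bridge; C12 ketone, C10=C11 (C20 on C10), 19-CH3 α on C7, 18-CH2OTBS β on C4, H-14 α, H-9 α, C1 ethylene ketal | CC(C)(C)[Si](C)(C)OC[C@@]12CC[C@@]3(C)C[C@H]4O[C@@]3(C(=O)C=C4C)[C@H]1C1(OCCO1)CC2 | intermediate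
15 | C1 ketone from 14 (1,12-dione, bridge retained) | CC(C)(C)[Si](C)(C)OC[C@@]12CC[C@@]3(C)C[C@H]4O[C@@]3(C(=O)C=C4C)[C@H]1C(=O)CC2 | intermediate
16 | lithium C1(O)=C2 enolate of 15 | CC(C)(C)[Si](C)(C)OC[C@@]12CC[C@@]3(C)C[C@H]4O[C@@]3(C(=O)C=C4C)[C@H]1C(O[Li])=CC2 | intermediate
17 | 2α-hydroxy-1-ketone | CC(C)(C)[Si](C)(C)OC[C@@]12CC[C@@]3(C)C[C@H]4O[C@@]3(C(=O)C=C4C)[C@H]1C(=O)[C@H](O)C2 | intermediate
18 | 2β-(bromoacetoxy)-1-ketone | CC(C)(C)[Si](C)(C)OC[C@@]12CC[C@@]3(C)C[C@H]4O[C@@]3(C(=O)C=C4C)[C@H]1C(=O)[C@@H](OC(=O)CBr)C2 | intermediate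
19 | diiodosamarium ester enolate derived from 18 | CC(C)(C)[Si](C)(C)OC[C@@]12CC[C@@]3(C)C[C@H]4O[C@@]3(C(=O)C=C4C)[C@H]1C(=O)[C@@H](OC(=C)O[Sm](I)I)C2 | intermediate
20 | 1α-hydroxy-17,2β-lactone (C15H2, cis-fused); ring C 9β-hydroxy-10-en-12-one, H-13 β; 18-OTBS | C1C(=O)O[C@H]2C[C@]3(CO[Si](C)(C)C(C)(C)C)CC[C@@]4(C)C[C@@H](O)C(C)=CC(=O)[C@@H]4[C@H]3[C@@]12O | intermediate
21 | 9α-[N-amino-N-(2-nitrophenylsulfonyl)amino] adduct of 20 | C1C(=O)O[C@H]2C[C@]3(CO[Si](C)(C)C(C)(C)C)CC[C@@]4(C)C[C@H](N(N)S(=O)(=O)c5ccccc5[N+](=O)[O-])C(C)=CC(=O)[C@@H]4[C@H]3[C@@]12O | intermediate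
22 | 9α-diazenyl (allylic diazene) compound | C1C(=O)O[C@H]2C[C@]3(CO[Si](C)(C)C(C)(C)C)CC[C@@]4(C)C[C@H](N=N)C(C)=CC(=O)[C@@H]4[C@H]3[C@@]12O | intermediate
23 | 9-en-12-one (β,γ-unsaturated ketone), C11H2, H-13 β; hydroxy lactone and 18-OTBS as in 20 | C1C(=O)O[C@H]2C[C@]3(CO[Si](C)(C)C(C)(C)C)CC[C@@]4(C)CC=C(C)CC(=O)[C@@H]4[C@H]3[C@@]12O | intermediate
24 | C12 tosylhydrazone of 23 | C1C(=O)O[C@H]2C[C@]3(CO[Si](C)(C)C(C)(C)C)CC[C@@]4(C)CC=C(C)CC(=NNS(=O)(=O)c5ccc(C)cc5)[C@@H]4[C@H]3[C@@]12O | intermediate
25 | 9-ene with C12H2; 1α-hydroxy-17,2β-lactone, 18-OTBS | C1C(=O)O[C@H]2C[C@]3(CO[Si](C)(C)C(C)(C)C)CC[C@@]4(C)CC=C(C)CC[C@@H]4[C@H]3[C@@]12O | intermediate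
26 | 15-(dimethylaminomethyl) lactone (C15 epimers) | CN(C)CC1C(=O)O[C@H]2C[C@]3(CO[Si](C)(C)C(C)(C)C)CC[C@@]4(C)CC=C(C)CC[C@@H]4[C@H]3[C@@]12O | intermediate
27 | 15-(trimethylammoniomethyl) lactone iodide | C[N+](C)(C)CC1C(=O)O[C@H]2C[C@]3(CO[Si](C)(C)C(C)(C)C)CC[C@@]4(C)CC=C(C)CC[C@@H]4[C@H]3[C@@]12O.[I-] | intermediate
28 | 15(16)-methylene-1α-hydroxy-17,2β-lactone, 9-ene, 18-OTBS | C=C1C(=O)O[C@H]2C[C@]3(CO[Si](C)(C)C(C)(C)C)CC[C@@]4(C)CC=C(C)CC[C@@H]4[C@H]3[C@@]12O | intermediate
29 | 18-alcohol (1α,18-diol) | C=C1C(=O)O[C@H]2C[C@]3(CO)CC[C@@]4(C)CC=C(C)CC[C@@H]4[C@H]3[C@@]12O | intermediate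
30 | 18-acetate, 9-ene | C=C1C(=O)O[C@H]2C[C@]3(COC(C)=O)CC[C@@]4(C)CC=C(C)CC[C@@H]4[C@H]3[C@@]12O | intermediate
31 | CNP0404717.1: 18-acetoxy-9β,10β-epoxy-1α-hydroxy-15(16)-methylene-17,2β-lactone | C=C1C(=O)O[C@H]2C[C@]3(COC(C)=O)CC[C@@]4(C)C[C@H]5O[C@@]5(C)CC[C@@H]4[C@H]3[C@@]12O | target

Total step count: 18.
Longest linear sequence: 18 steps (1 → 3 → 7 → 14 → 20 → 31); 17 steps from 4.

Steps most likely to fail

Step 13. The displacement at C9 has to enter from the α face past the axial C19 methyl. If it is slow, the oxyphosphonium may eliminate or be attacked in the SN2′ sense at C11, which after loss of N2 would return a conjugated enone without transposition. The fallback sets out from 20: acetylation of the 9β-hydroxyl (Ac2O, pyridine, DMAP, 0 °C, tertiary 1α-hydroxyl untouched) gives the γ-acetoxy enone F1. SmI2 (2.5 equiv) in THF/t-BuOH at −78 °C then expels acetate from the enone ketyl to give a samarium dienolate, and kinetic protonation at the α-carbon C11 gives the deconjugated ketone. The route is rejoined at 23.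

Step 11. Inversion at C2 requires entry on the β face, cis to C18. The activated α-ketol may instead enolise (ketol shift, loss of configuration at C2) or be acylated with retention through an acyloxyphosphonium pathway. The fallback sets out from 15: TMSOTf/Et3N gives the trimethylsilyl enol ether F2, and NBS (THF, −78 °C) brominates it anti to C18 to give the 2α-bromo ketone F3. Caesium chloroacetate (DMF, rt) displaces bromide with inversion to give the 2β-chloroacetate F4, and NaI in acetone gives the 2β-iodoacetate F5. Under the conditions of step 12, F5 should undergo the same reductive aldol lactonisation and C13–O cleavage. The route is rejoined at 20.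

Step 2. Three events share one flask: transfer of the butenyl group from the mixed zinc reagent to copper may be slow or poorly face-selective if lithium halide is carried over, facial discrimination in the aldol capture may be poor, and the C13 oxygen function may β-eliminate (furfurylidene ketone formation) during in situ lactonisation. The fallback sets out from 1 and 4: 1 and Mg in Et2O give (3-methylbut-3-en-1-yl)magnesium bromide F6. F6 is added slowly to 4 with Cu(OTf)2 and a chiral imidazolinium-derived carbene ligand in Et2O at −30 °C (copper-catalysed asymmetric conjugate addition of a Grignard reagent). The magnesium enolate is trapped with TMSCl/Et3N to give methyl (R)-1-(3-methylbut-3-en-1-yl)-3-(trimethylsilyloxy)cyclopent-2-ene-1-carboxylate F7, which is purified. A separate Lewis acid-mediated Mukaiyama aldol addition to 5 (BF3·OEt2, CH2Cl2, −78 °C), followed by acid-catalysed lactonisation of the cis adduct (PPTS), rejoins the route at 7.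

Further compounds
F1 | step 13 | 9β-acetate of 20 (γ-acetoxy enone) | C1C(=O)O[C@H]2C[C@]3(CO[Si](C)(C)C(C)(C)C)CC[C@@]4(C)C[C@@H](OC(C)=O)C(C)=CC(=O)[C@@H]4[C@H]3[C@@]12O
F2 | step 11 | trimethylsilyl C1(O)=C2 enol ether of 15 | CC(C)(C)[Si](C)(C)OC[C@@]12CC[C@@]3(C)C[C@H]4O[C@@]3(C(=O)C=C4C)[C@H]1C(O[Si](C)(C)C)=CC2
F3 | step 11 | 2α-bromo-1-ketone | CC(C)(C)[Si](C)(C)OC[C@@]12CC[C@@]3(C)C[C@H]4O[C@@]3(C(=O)C=C4C)[C@H]1C(=O)[C@H](Br)C2
F4 | step 11 | 2β-(chloroacetoxy)-1-ketone | CC(C)(C)[Si](C)(C)OC[C@@]12CC[C@@]3(C)C[C@H]4O[C@@]3(C(=O)C=C4C)[C@H]1C(=O)[C@@H](OC(=O)CCl)C2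
F5 | step 11 | 2β-(iodoacetoxy)-1-ketone | CC(C)(C)[Si](C)(C)OC[C@@]12CC[C@@]3(C)C[C@H]4O[C@@]3(C(=O)C=C4C)[C@H]1C(=O)[C@@H](OC(=O)CI)C2
F6 | step 2 | (3-methylbut-3-en-1-yl)magnesium bromide | C=C(C)CC[Mg]Br
F7 | step 2 | methyl (R)-1-(3-methylbut-3-en-1-yl)-3-(trimethylsilyloxy)cyclopent-2-ene-1-carboxylate | C=C(C)CC[C@@]1(C(=O)OC)CCC(O[Si](C)(C)C)=C1
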